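The flask delta holds the smaller charge of substrate and is read up to 15.0 min; one way to carry it to 40 min is on its neighbour alpha, which has the same acid but more substrate.

| flask | substrate | acid | remark | time |
|---|---|---|---|---|
| delta | 0.10 M | 0.10 mM | the very flask that is asked about, followed so far |  |
| alpha | 0.15 M | 0.10 mM | run made earlier |  |
| flask | 0.10 M | 0.100 mM |  | 40 min |

- delta (time / min: substrate / %, product / %): 2.50: 90.4, 6.0; 5.00: 80.1, 14.5; 6.00: 75.0, 16.8; 10.0: 58.9, 29.2; 12.0: 52.7, 34.3; 15.0: 44.3, 42.2
- alpha (time / min: substrate / %, product / %): 3.00: 86.5, 7.7; 5.00: 75.2, 15.8; 8.00: 61.5, 24.9; 12.0: 45.7, 38.1; 15.0: 37.1, 45.0; 25.0: 19.5, 62.3; 40.0: 9.6, 77.3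

(each reading ± 0.5 percentage points)

- part of the substrate that has reacted at 40 min
- pH of the solution at 40 min

- acid is the free proton; pH is minus the decimal logarithm of its molar concentration
- a reading or a percentage of product counts all its forms, free or not
- what has gone from substrate into another species counts as reacted, even if it can come back
- a reading of substrate is of its free form alone

Follow one substrate molecule: each minute it stays free or leaves, and leaving counts as reacted even if it can come back, so the reacted part is what the substrate reading lacks of the charge. Its average chance of leaving, the natural logarithm of charge over remainder divided by the time, is an average pseudo-first-order constant. Over 15.0 min it reads 0.0543 min⁻¹ in delta and 0.0661 min⁻¹ in alpha, so alpha runs ahead. Within delta the chance climbs, from 0.0444 min⁻¹ early to 0.0570 min⁻¹ late, and by 15.0 min alpha holds more product, 0.0675 M against 0.0422 M.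

The pace ratio, alpha's average chance over delta's, is 1.22. Taken as alpha on a slower clock, delta at 40 min stands where alpha stands at 32.8 min. Alpha's readings, interpolated in their logarithms, leave 13.5% there, so this reckoning of my own gives 86.5% reacted; it gives no pH. The forecast says 88% and pH 3.64, noting “Scaling alpha's time by 1.2 gives about 13%”; its reacted part stands 1.5 percentage points above mine.

The flask gives 87.0% reacted, against the pace ratio's 86.5%, and pH 3.49.

    weak acid → by-product carried off (k = 3.68 × 10⁻⁴ s⁻¹)
    substrate + product ⇌ idle adduct, settled at all times (K = 12.6 M⁻¹)
    substrate + acid → weak acid + acid + product (k = 2.73 M⁻¹ s⁻¹)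
    weak acid ⇌ conjugate base + acid, settled at all times (K = 1.60 × 10⁻⁶ M)
    substrate → weak acid + product (k = 8.94 × 10⁻⁵ s⁻¹)

At 40.0 min its acid stands at 324% of its own charge. The pace ratio sends the neighbouring flask, the same one read at 10 min, to alpha's 8.21 min, where alpha's readings leave 60.5% substrate, hence 39.5% reacted, and that neighbouring flask stands at 41.1%.

All runs were computed for substances that don't exist, noise included.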